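(The constants are made up; the run is a simulation.)

This chemistry is slow enough to follow stage by stage, and one ratio carries the story: target over substrate, both as fractions of the charge.

    substrate ⇌ target (K1 = 0.51, k1 = 8.4 × 10⁻⁵ /s)
    substrate ⇌ isomer of the product A (K2 = 16, k2 = 4.9 × 10⁻⁵ /s)
    substrate ⇌ third isomer (K3 = 55, k3 = 2.3 × 10⁻⁶ /s)
    substrate ⇌ dormant form (K4 = 0.54, k4 = 4.4 × 10⁻⁶ /s)
    target ⇌ isomer of the product B (K5 = 0.15, k5 = 1.1 × 10⁻⁵ /s)

| setting | east | south-west | south-east |
|---|---|---|---|
| substrate | 0.21 M | 0.21 M | 0.21 M |
| time | 5.0 h | 5.0 h |  |
| remark | everything together in a closed stirred flask, run for 5.0 h | plug flow through a tube for 5.0 h, no back-mixing | a single well-mixed tank run continuously and read at steady state, 5.0 h in it on average |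

1. the set-up with the highest amount of target at the outlet or at the end, in percent of the substrate put in ("none" if the first two lie within 2 percentage points) (east / south-west / south-east / none)
2. amount of target at the outlet or at the end, in percent of the substrate put in, east
3. amount of target at the outlet or at the end, in percent of the substrate put in, south-west
4. amount of target at the outlet or at the end, in percent of the substrate put in, south-east

1. First instants. The charge is substrate, with no target yet. Substrate leaves at 1.40 × 10⁻⁴ /s in total, counting forward steps, and the step to target takes 0.601 of that, more than any other exit.

2. The crossing. Target gains its forward constant times the substrate fraction. It loses 1.76 × 10⁻⁴ /s times its own fraction, the way back to substrate plus the way on to isomer of the product B. I leave out the return from that isomer. The gain and the loss meet when target over substrate reaches 0.478, which I call the turning ratio. In the closed flask and the tube, target rises below it and falls above it. Target is an intermediate in those two, and there this ratio marks its maximum.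

3. Closed flask and tube. With forward drains, the pair substrate and target has a fast rate 2.77 × 10⁻⁴ /s and a slow rate 3.87 × 10⁻⁵ /s, the fast one well ahead. In this reckoning the crossing falls at 2.30 h, with target near 22.0%. After it, the reckoned target follows substrate down at the slow rate. At 5.0 h I reckon 17.3% in the closed flask, and the same in the tube, where each slice lives the same history. I count no return from isomer of the product A, which adds substrate, so I hold this figure as low.

4. Tank. Washout joins target's losses, so the tank's ratio stands at 0.363, below the turning ratio. The substrate balance gives 41.0% substrate, hence 14.9% target. I commit to a tie between closed flask and tube, with the tank lower.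

5. The forecast says none, with 18.6% east, 18.6% south-west and 15.9% south-east, higher than my figures, on the grounds that “The closed stirred flask and the plug-flow tube have the same time history”.

6. The simulation gives none: 18.5% in the closed flask, 18.5% in the tube and 15.9% in the tank. The closed flask ends with 30.5% substrate, so its ratio reads 0.607, above the turning ratio 0.478, which puts that reading past the crossing. In the tank, substrate stands at 42.5% and the ratio reads 0.374, below the turning ratio, beside my tank ratio of 0.363.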